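**Plan**

Ring A is the terminal ring whose OMe is para to its bridge carbon (going round from the bridge carbon: C–OH, C–CH3, C–OMe, C–butanoyl, C–OH); ring B is the other terminal ring, with OMe ortho to its bridge carbon.
Retrosynthesis: the aryl–C(=O) bonds of the butanoyl groups on the central ring and on ring B are cut first, then five benzyl ethers. Ring A is then cut at two bonds, methyl carbon–methoxy carbon and butanoyl carbon–hydroxyl carbon, because its adjacent methoxy and butanoyl carbons are the two alkyne carbons of 1-methoxyhex-1-yn-3-one and its other four carbons (hydroxyl, bridge, hydroxyl, methyl) are the backbone of a bis-silylated 2-(arylmethyl)-3-oxopentanoate.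
The ring A bridge is cut at a Knoevenagel C=C (aryl aldehyde plus methyl 3-oxopentanoate); the central–ring B bridge is cut at an aryllithium/aldehyde union.
Forward: the ring B aldehyde and a dibrominated central ring are made from purchased benzenoids, joined, deoxygenated, formylated, homologated to the keto ester and silylated. Ring A is the only ring that is built (step 15); debenzylation and twofold acylation finish the route.
Stereochemistry: the target has no stereocentre, so none has to be set.

Key step: step 15

Remark: ArCB stands for the 2,4,6-tris(benzyloxy)-3-{[4,6-bis(benzyloxy)-2-methoxy-3-methylphenyl]methyl}phenyl group, i.e. the benzyl-protected central ring carrying ring B.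
Remark: all carbinol, keto ester and cycloadduct stereocentres and all alkylidene or enol ether geometries on the way are transient; they are carried as racemates or mixtures because later steps erase them.
Remark: 1,3,5-triacetoxybenzene is assumed to be purchased as the source of the central ring; the methoxy ynone and the bis-silyloxy diene are moisture-sensitive and are each to be prepared directly before step 15.

**Route**

Step 1
Reactants: 1 chloroacetaldehyde dimethyl acetal; 2 butanal
Product: 4 1-methoxyhex-1-yn-3-ol (racemic), via lithium methoxyacetylide 3 (not isolated)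
Conditions: LiNEt2 (3 equiv, from Et2NH and n-BuLi), THF, 0 °C; then 2, −78 → 0 °C; H2O
Reagents that add atoms: none
Why: The lithium amide removes methanol and HCl from the chloroacetal and deprotonates the resulting methoxyacetylene, and the acetylide adds 1,2 to the aldehyde (acetylide addition); the carbinol centre forms racemic and is oxidised away in step 2.

Step 2
Reactants: 4 1-methoxyhex-1-yn-3-ol
Product: 5 1-methoxyhex-1-yn-3-one
Conditions: MnO2 (activated, excess), CH2Cl2, rt
Reagents that add atoms: none
Why: MnO2 oxidises the propargylic alcohol under neutral heterogeneous conditions (propargylic alcohol oxidation), which should spare the acid-labile ynol ether.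

Step 3
Reactants: 6 2,4,6-trihydroxytoluene
Product: 8 2,4,6-trihydroxy-3-methylbenzaldehyde, via aryl iminium chloride 7 (not isolated)
Conditions: POCl3, DMF, EtOAc, 0 °C → rt; then H2O, 60 °C
Reagents that add atoms: N,N-dimethylformamide CN(C)C=O; water O
Why: Vilsmeier–Haack formylation of a phloroglucinol; the two open ring positions of 6 are equivalent and the iminium group deactivates the ring against a second attack.

Step 4
Reactants: 8 2,4,6-trihydroxy-3-methylbenzaldehyde
Product: 9 4,6-bis(benzyloxy)-2-hydroxy-3-methylbenzaldehyde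
Conditions: BnBr (2.05 equiv), K2CO3, DMF, 0 °C → rt
Reagents that add atoms: benzyl bromide BrCc1ccccc1
Why: Williamson etherification that should follow the usual order for 2,4,6-trihydroxyaryl carbonyl compounds, the para hydroxyl first and then the less hindered chelated ortho hydroxyl, so that the hydroxyl between CHO and CH3 stays free in its hydrogen bond; any regioisomer would be removed by crystallisation or chromatography.

Step 5
Reactants: 9 4,6-bis(benzyloxy)-2-hydroxy-3-methylbenzaldehyde
Product: 10 4,6-bis(benzyloxy)-2-methoxy-3-methylbenzaldehyde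
Conditions: MeI, K2CO3, DMF, 50 °C
Reagents that add atoms: iodomethane CI
Why: Williamson O-methylation of the one remaining, chelated phenol, which needs only mild heating in a dipolar solvent; this fixes OMe between the methyl carbon and the future bridge carbon of ring B.

Step 6
Reactants: 11 1,3,5-triacetoxybenzene
Product: 12 1,3,5-tris(benzyloxy)benzene
Conditions: BnCl, NaH (excess), DMF; H2O (3 equiv, added slowly), 0 °C → rt
Reagents that add atoms: benzyl chloride ClCc1ccccc1
Why: Hydroxide formed in the flask frees each phenoxide in the presence of excess benzyl chloride, so O-benzylation (Williamson) should outrun the C-benzylation that troubles free phloroglucinol.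

Step 7
Reactants: 12 1,3,5-tris(benzyloxy)benzene
Product: 13 2,4-dibromo-1,3,5-tris(benzyloxy)benzene
Conditions: NBS (2.0 equiv), CH2Cl2, 0 °C → rt
Reagents that add atoms: N-bromosuccinimide O=C1CCC(=O)N1Br
Why: Electrophilic aromatic bromination of a 1,3,5-trialkoxybenzene; the three ring positions are equivalent, so only one dibromide is possible, and the third bromination is slower.

Step 8
Reactants: 13 2,4-dibromo-1,3,5-tris(benzyloxy)benzene; 10 4,6-bis(benzyloxy)-2-methoxy-3-methylbenzaldehyde
Product: 15 [3-bromo-2,4,6-tris(benzyloxy)phenyl][4,6-bis(benzyloxy)-2-methoxy-3-methylphenyl]methanol (racemic), via aryllithium 14 (not isolated)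
Conditions: n-BuLi (1.0 equiv), THF, −78 °C; then 10, −78 → −20 °C; H2O
Reagents that add atoms: none
Why: Bromine–lithium exchange at −78 °C is faster than deprotonation of the benzyl ethers and stops after one exchange with one equivalent of n-BuLi, and the aryllithium adds 1,2 to the aldehyde; the carbinol centre is racemic and is removed in step 9.

Step 9
Reactants: 15 the diaryl carbinol
Product: 16 1,3,5-tris(benzyloxy)-2-bromo-4-{[4,6-bis(benzyloxy)-2-methoxy-3-methylphenyl]methyl}benzene (ArCB–Br)
Conditions: Et3SiH, CF3CO2H, CH2Cl2, −40 → 0 °C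
Reagents that add atoms: none
Why: Ionic hydrogenation: the carbinol ionises to a diarylmethyl cation stabilised by six alkoxy groups, which takes hydride from the silane; the aryl bromide and the benzyl ethers should tolerate brief cold acid.

Step 10
Reactants: 16 ArCB–Br
Product: 18 2,4,6-tris(benzyloxy)-3-{[4,6-bis(benzyloxy)-2-methoxy-3-methylphenyl]methyl}benzaldehyde (ArCB–CHO), via aryllithium 17 (not isolated)
Conditions: n-BuLi, THF, −78 °C; then DMF, −78 → 0 °C; H2O
Reagents that add atoms: N,N-dimethylformamide CN(C)C=O
Why: A second bromine–lithium exchange and formylation of the aryllithium with DMF (Bouveault-type aldehyde synthesis) place the carbon that becomes the ring A bridge at a position fixed by the bromine.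

Step 11
Reactants: 18 ArCB–CHO; 19 methyl 3-oxopentanoate
Product: 20 methyl 2-(ArCB-methylidene)-3-oxopentanoate (E/Z mixture)
Conditions: piperidine (cat.), AcOH (cat.), benzene, reflux, Dean–Stark trap
Reagents that add atoms: none
Why: Knoevenagel condensation through the piperidinium iminium ion with azeotropic removal of water; the alkene geometry is irrelevant because step 12 reduces it.

Step 12
Reactants: 20 the alkylidene keto ester
Product: 21 methyl 2-(ArCB-methyl)-3-oxopentanoate (racemic)
Conditions: Hantzsch ester (diethyl 2,6-dimethyl-1,4-dihydropyridine-3,5-dicarboxylate), SiO2, toluene, 70 °C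
Reagents that add atoms: none
Why: Transfer hydrogenation by the dihydropyridine delivers hydride only to the β-carbon of the doubly activated alkene (conjugate reduction) and leaves ketone, ester and benzyl ethers alone; the new α-carbon centre is racemic and disappears on enolisation.

Step 13
Reactants: 21 the keto ester
Product: 22 methyl 2-(ArCB-methyl)-3-(trimethylsilyloxy)pent-2-enoate (E/Z mixture)
Conditions: Me3SiCl, Et3N, benzene, rt
Reagents that add atoms: chlorotrimethylsilane C[Si](C)(C)Cl
Why: Soft enolisation and O-silylation of the β-keto ester at the ketone oxygen (silyl enol ether formation); the enol ether geometry has no consequence.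

Step 14
Reactants: 22 the mono-silyl enol ether
Product: 23 (3Z)-2-(ArCB-methyl)-1-methoxy-1,3-bis(trimethylsilyloxy)penta-1,3-diene (ketene acetal geometry not defined)
Conditions: LiN(i-Pr)2, THF, −78 °C; then Me3SiCl, −78 → 0 °C
Reagents that add atoms: chlorotrimethylsilane C[Si](C)(C)Cl
Why: Deprotonation of the γ-methylene of the β-silyloxy enoate gives a vinylogous ester enolate that is silylated at the ester oxygen (the standard two-stage preparation of 1-alkoxy-1,3-bis(silyloxy)dienes); the diene is used crude with exclusion of moisture.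

Step 15
Reactants: 23 the bis-silyloxy diene; 5 1-methoxyhex-1-yn-3-one
Product: 25 1-[3-(ArCB-methyl)-2,4-dihydroxy-6-methoxy-5-methylphenyl]butan-1-one, via cyclohexadiene cycloadduct 24 (not isolated)
Conditions: toluene, −20 → 60 °C; then 1 M HCl, THF, 0 °C → rt
Reagents that add atoms: none
Why: The electron-rich diene and the ynone combine in a Diels–Alder reaction that is concerted but asynchronous: the methyl-bearing diene terminus, the most nucleophilic carbon, bonds first to the methoxy-bearing β-carbon of the ynone (the bond between the methyl carbon and the methoxy carbon of ring A), and the ketene acetal carbon then bonds to the acyl-bearing α-carbon (the bond between the butanoyl carbon and its neighbouring hydroxyl carbon). The closest known reaction type is the cycloaddition–aromatisation of 1-alkoxy-1,3-bis(silyloxy)dienes with acetylenic esters and ketones to give resorcinols. Ring A closes in the [4+2] mode; in the stepwise limit this is a Mukaiyama–Michael addition followed by 6-exo-trig attack of the allenolate on the silylated ester carbon. The two sp3 centres of cycloadduct 24 form without control and vanish when methanol leaves the former ketene acetal carbon and acid hydrolyses the two silyl ethers, so that this carbon keeps its oxygen as the hydroxyl beside the butanoyl group and the former ketone carbon carries the hydroxyl beside the methyl group. The step needs regioselectivity, which the matched polarisation of the partners secures (donor terminus to acceptor β-carbon, placing OMe next to CH3 and butanoyl between OMe and OH), and it needs ring closure to outrun addition–elimination at the methoxy carbon, which the thermal conditions without Lewis acid should favour.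

Step 16
Reactants: 25 the ring A-complete pentabenzyl ether
Product: 26 1-[3-({3-[(4,6-dihydroxy-2-methoxy-3-methylphenyl)methyl]-2,4,6-trihydroxyphenyl}methyl)-2,4-dihydroxy-6-methoxy-5-methylphenyl]butan-1-one
Conditions: H2 (1 atm), Pd/C, EtOAc–MeOH, rt
Reagents that add atoms: none
Why: Hydrogenolysis of aryl benzyl ethers over Pd/C; the chelated, doubly ortho-substituted aryl ketone and the diarylmethane bridges should not be reduced under one atmosphere of hydrogen, and the air-sensitive heptaphenol is carried on directly.

Step 17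
Reactants: 26 the heptaphenol
Product: 28 1-[3-({3-butanoyl-5-[(3-butanoyl-2,4-dihydroxy-6-methoxy-5-methylphenyl)methyl]-2,4,6-trihydroxyphenyl}methyl)-2,4-dihydroxy-6-methoxy-5-methylphenyl]butan-1-one (target CNP0171986.0), via bis(ketiminium) dichloride 27 (not isolated)
Conditions: PrCN, ZnCl2, HCl (g), Et2O–EtOAc, 0 °C; then H2O, 90 °C
Reagents that add atoms: butanenitrile CCCC#N; water O
Why: Houben–Hoesch acylation: the nitrilium electrophile can attack only the single free ring carbon of the central ring and of ring B, each flanked by two hydroxyls, since ring A is fully substituted, and the ketiminium salts are hydrolysed to the ketones.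

**Compound list**

1 | chloroacetaldehyde dimethyl acetal (2-chloro-1,1-dimethoxyethane) | COC(CCl)OC | starting material
2 | butanal | CCCC=O | starting material
3 | lithium methoxyacetylide | [Li]C#COC | intermediate
4 | 1-methoxyhex-1-yn-3-ol (racemic) | CCCC(O)C#COC | intermediate
5 | 1-methoxyhex-1-yn-3-one | CCCC(=O)C#COC | intermediate
6 | 2,4,6-trihydroxytoluene | Cc1c(O)cc(O)cc1O | starting material
7 | N-[(2,4,6-trihydroxy-3-methylphenyl)methylidene]-N-methylmethanaminium chloride | Cc1c(O)cc(O)c(C=[N+](C)C)c1O.[Cl-] | intermediate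
8 | 2,4,6-trihydroxy-3-methylbenzaldehyde | Cc1c(O)cc(O)c(C=O)c1O | intermediate
9 | 4,6-bis(benzyloxy)-2-hydroxy-3-methylbenzaldehyde | Cc1c(O)c(C=O)c(OCc2ccccc2)cc1OCc1ccccc1 | intermediate
10 | 4,6-bis(benzyloxy)-2-methoxy-3-methylbenzaldehyde | COc1c(C)c(OCc2ccccc2)cc(OCc2ccccc2)c1C=O | intermediate
11 | 1,3,5-triacetoxybenzene (phloroglucinol triacetate) | CC(=O)Oc1cc(OC(C)=O)cc(OC(C)=O)c1 | starting material
12 | 1,3,5-tris(benzyloxy)benzene | c1ccc(COc2cc(OCc3ccccc3)cc(OCc3ccccc3)c2)cc1 | intermediate
13 | 2,4-dibromo-1,3,5-tris(benzyloxy)benzene | Brc1c(OCc2ccccc2)cc(OCc2ccccc2)c(Br)c1OCc1ccccc1 | intermediate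
14 | [3-bromo-2,4,6-tris(benzyloxy)phenyl]lithium | [Li]c1c(OCc2ccccc2)cc(OCc2ccccc2)c(Br)c1OCc1ccccc1 | intermediate
15 | [3-bromo-2,4,6-tris(benzyloxy)phenyl][4,6-bis(benzyloxy)-2-methoxy-3-methylphenyl]methanol (racemic) | OC(c1c(OCc2ccccc2)cc(OCc2ccccc2)c(Br)c1OCc1ccccc1)c1c(OCc2ccccc2)cc(OCc2ccccc2)c(C)c1OC | intermediate
16 | 1,3,5-tris(benzyloxy)-2-bromo-4-{[4,6-bis(benzyloxy)-2-methoxy-3-methylphenyl]methyl}benzene (ArCB–Br) | Brc1c(OCc2ccccc2)cc(OCc2ccccc2)c(Cc2c(OCc3ccccc3)cc(OCc3ccccc3)c(C)c2OC)c1OCc1ccccc1 | intermediate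
17 | ArCB–Li, the aryllithium from 16 | [Li]c1c(OCc2ccccc2)cc(OCc2ccccc2)c(Cc2c(OCc3ccccc3)cc(OCc3ccccc3)c(C)c2OC)c1OCc1ccccc1 | intermediate
18 | 2,4,6-tris(benzyloxy)-3-{[4,6-bis(benzyloxy)-2-methoxy-3-methylphenyl]methyl}benzaldehyde (ArCB–CHO) | O=Cc1c(OCc2ccccc2)cc(OCc2ccccc2)c(Cc2c(OCc3ccccc3)cc(OCc3ccccc3)c(C)c2OC)c1OCc1ccccc1 | intermediate
19 | methyl 3-oxopentanoate | CCC(=O)CC(=O)OC | starting material
20 | methyl 2-(ArCB-methylidene)-3-oxopentanoate (E/Z mixture) | CCC(=O)C(=Cc1c(OCc2ccccc2)cc(OCc2ccccc2)c(Cc2c(OCc3ccccc3)cc(OCc3ccccc3)c(C)c2OC)c1OCc1ccccc1)C(=O)OC | intermediate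
21 | methyl 2-(ArCB-methyl)-3-oxopentanoate (racemic) | CCC(=O)C(Cc1c(OCc2ccccc2)cc(OCc2ccccc2)c(Cc2c(OCc3ccccc3)cc(OCc3ccccc3)c(C)c2OC)c1OCc1ccccc1)C(=O)OC | intermediate
22 | methyl 2-(ArCB-methyl)-3-(trimethylsilyloxy)pent-2-enoate (E/Z mixture) | CCC(O[Si](C)(C)C)=C(Cc1c(OCc2ccccc2)cc(OCc2ccccc2)c(Cc2c(OCc3ccccc3)cc(OCc3ccccc3)c(C)c2OC)c1OCc1ccccc1)C(=O)OC | intermediate
23 | (3Z)-2-(ArCB-methyl)-1-methoxy-1,3-bis(trimethylsilyloxy)penta-1,3-diene (ketene acetal geometry not defined) | C/C=C(O[Si](C)(C)C)/C(Cc1c(OCc2ccccc2)cc(OCc2ccccc2)c(Cc2c(OCc3ccccc3)cc(OCc3ccccc3)c(C)c2OC)c1OCc1ccccc1)=C(OC)O[Si](C)(C)C | intermediate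
24 | 1-[5-(ArCB-methyl)-2,6-dimethoxy-3-methyl-4,6-bis(trimethylsilyloxy)cyclohexa-1,4-dien-1-yl]butan-1-one (diastereomer mixture) | CCCC(=O)C1=C(OC)C(C)C(O[Si](C)(C)C)=C(Cc2c(OCc3ccccc3)cc(OCc3ccccc3)c(Cc3c(OCc4ccccc4)cc(OCc4ccccc4)c(C)c3OC)c2OCc2ccccc2)C1(OC)O[Si](C)(C)C | intermediate
25 | 1-[3-(ArCB-methyl)-2,4-dihydroxy-6-methoxy-5-methylphenyl]butan-1-one | CCCC(=O)c1c(O)c(Cc2c(OCc3ccccc3)cc(OCc3ccccc3)c(Cc3c(OCc4ccccc4)cc(OCc4ccccc4)c(C)c3OC)c2OCc2ccccc2)c(O)c(C)c1OC | intermediate
26 | 1-[3-({3-[(4,6-dihydroxy-2-methoxy-3-methylphenyl)methyl]-2,4,6-trihydroxyphenyl}methyl)-2,4-dihydroxy-6-methoxy-5-methylphenyl]butan-1-one | CCCC(=O)c1c(O)c(Cc2c(O)cc(O)c(Cc3c(O)cc(O)c(C)c3OC)c2O)c(O)c(C)c1OC | intermediate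
27 | bis(ketiminium) dichloride of the target (C=NH2+ in place of the central and ring B ketone C=O) | CCCC(=[NH2+])c1c(O)c(Cc2c(O)c(C)c(OC)c(C(=O)CCC)c2O)c(O)c(Cc2c(O)c(C(=[NH2+])CCC)c(O)c(C)c2OC)c1O.[Cl-].[Cl-] | intermediate
28 | 1-[3-({3-butanoyl-5-[(3-butanoyl-2,4-dihydroxy-6-methoxy-5-methylphenyl)methyl]-2,4,6-trihydroxyphenyl}methyl)-2,4-dihydroxy-6-methoxy-5-methylphenyl]butan-1-one (CNP0171986.0) | CCCC(=O)c1c(O)c(Cc2c(O)c(C)c(OC)c(C(=O)CCC)c2O)c(O)c(Cc2c(O)c(C(=O)CCC)c(O)c(C)c2OC)c1O | target

**Step count and risks**

Total steps: 17. Longest linear sequence: 13 steps (steps 3, 4, 5 and 8 to 17, from 2,4,6-trihydroxytoluene).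

Steps most likely to fail:

1. Step 15. The donor methoxy group may deactivate the ynone so that cycloaddition stalls; conjugate addition may be followed by expulsion of methoxide instead of ring closure; or the diene may lose its silyl groups before it reacts. In that case ring A would be brought in preformed. The fallback sets out from aldehydes 18 and 10 and comes back to the route at 25. Aldehyde 18 is reduced (NaBH4, THF–MeOH) to the benzylic alcohol ArCB-methanol F1. Aldehyde 10 is treated with n-PrMgBr to give 1-[4,6-bis(benzyloxy)-2-methoxy-3-methylphenyl]butan-1-ol F2, which is oxidised (Dess–Martin periodinane) to 1-[4,6-bis(benzyloxy)-2-methoxy-3-methylphenyl]butan-1-one F3 and hydrogenolysed (H2, Pd/C) to 1-(4,6-dihydroxy-2-methoxy-3-methylphenyl)butan-1-one F4. Acid-catalysed Friedel–Crafts benzylation of F4, used in excess, with F1 (Sc(OTf)3 cat., CH2Cl2–MeNO2) at the single free ring carbon of F4, which lies between two hydroxyls, should give 25.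

2. Step 17. Acid may cleave or exchange the methylene bridges of the free heptaphenol, the reaction may stall after one acylation, or the polyphenol may oxidise in air. In that case the acyl groups would be introduced before deprotection. The fallback sets out from 25 and comes back at the target 28. Friedel–Crafts acylation with the mixed anhydride of butanoic acid and (CF3CO)2O (cat. H3PO4, CH2Cl2), followed by K2CO3 in MeOH to cleave any aryl esters formed on ring A, gives the bis-acylated pentabenzyl ether F5. Hydrogenolysis (H2, Pd/C, EtOAc–MeOH) then gives 28.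

3. Step 11. Condensation at the hindered, electron-rich aldehyde may be slow and the adduct may revert. In that case the three-carbon chain would be built through a more reactive carbon acid. The fallback sets out from 18 and comes back at 21. Reductive alkylation of Meldrum's acid (Meldrum's acid, Hantzsch ester, L-proline, EtOH, rt) gives 5-(ArCB-methyl)-2,2-dimethyl-1,3-dioxane-4,6-dione F6. Ring opening and decarboxylation (MeOH–pyridine, reflux) give methyl 3-(ArCB)propanoate F7. Crossed Claisen acylation of its enolate (LiN(i-Pr)2, 2 equiv, THF, −78 °C, then propanoyl chloride) gives 21.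

Further compounds
F1 | step 15 | ArCB-methanol | OCc1c(OCc2ccccc2)cc(OCc2ccccc2)c(Cc2c(OCc3ccccc3)cc(OCc3ccccc3)c(C)c2OC)c1OCc1ccccc1
F2 | step 15 | 1-[4,6-bis(benzyloxy)-2-methoxy-3-methylphenyl]butan-1-ol (racemic) | CCCC(O)c1c(OCc2ccccc2)cc(OCc2ccccc2)c(C)c1OC
F3 | step 15 | 1-[4,6-bis(benzyloxy)-2-methoxy-3-methylphenyl]butan-1-one | CCCC(=O)c1c(OCc2ccccc2)cc(OCc2ccccc2)c(C)c1OC
F4 | step 15 | 1-(4,6-dihydroxy-2-methoxy-3-methylphenyl)butan-1-one | CCCC(=O)c1c(O)cc(O)c(C)c1OC
F5 | step 17 | pentabenzyl ether of the target (central ring and ring B hydroxyls benzylated, ring A hydroxyls free) | CCCC(=O)c1c(O)c(Cc2c(OCc3ccccc3)c(C(=O)CCC)c(OCc3ccccc3)c(Cc3c(OCc4ccccc4)c(C(=O)CCC)c(OCc4ccccc4)c(C)c3OC)c2OCc2ccccc2)c(O)c(C)c1OC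
F6 | step 11 | 5-(ArCB-methyl)-2,2-dimethyl-1,3-dioxane-4,6-dione | CC1(C)OC(=O)C(Cc2c(OCc3ccccc3)cc(OCc3ccccc3)c(Cc3c(OCc4ccccc4)cc(OCc4ccccc4)c(C)c3OC)c2OCc2ccccc2)C(=O)O1
F7 | step 11 | methyl 3-(ArCB)propanoate | COC(=O)CCc1c(OCc2ccccc2)cc(OCc2ccccc2)c(Cc2c(OCc3ccccc3)cc(OCc3ccccc3)c(C)c2OC)c1OCc1ccccc1
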